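**Plan**

Ring A is numbered C1 (aroyl), C2 and C6 (OH), C3 and C5 (prenyl), C4 (OMe); ring B is the 3-hydroxyphenyl ring.
The last disconnection removes two MOM ethers (O6 of ring A, O3′ of ring B).
The key disconnection cuts the C1–C(=O) bond and the C2–O bond of ring A together. This is possible because C1 (aroyl) and C2 (OH) are neighbours and C6 on the other side of C1 carries an oxygen that polarises a C1–C2 aryne toward attack of a benzoate oxygen at C2.
The aryne precursor is cut at O–Tf, at both aryl–prenyl bonds and at the aryl–Si bond back to 5-methoxyresorcinol; the acid partner goes back to methyl 3-hydroxybenzoate.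
Forward: ring A is dressed by bis-MOM protection and three successive directed metalations (SiMe3, prenyl, prenyl), one MOM ether is exchanged for triflate, the rings are joined by the aryne insertion, and methanolysis frees the phenols; no ring is formed at any stage.
The target has no stereocentre and its alkenes carry two identical methyl groups, so no stereochemistry has to be set.

Key step: step 9

**Route**

Step 1
Reactants: 1 5-methoxyresorcinol (5-methoxybenzene-1,3-diol)
Product: 2 1-methoxy-3,5-bis(methoxymethoxy)benzene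
Conditions: MOMCl (2.5 equiv), i-Pr2NEt, CH2Cl2, 0 °C → rt
Reagents that add atoms: chloromethyl methyl ether, COCCl
Why: Williamson-type O-alkylation of both phenols under amine base should give the bis-acetal, whose MOM groups serve as directing groups in steps 2–4.

Step 2
Reactants: 2 1-methoxy-3,5-bis(methoxymethoxy)benzene
Product: 4 [4-methoxy-2,6-bis(methoxymethoxy)phenyl]trimethylsilane, via aryllithium 3 (not isolated)
Conditions: n-BuLi, TMEDA, THF, 0 °C; then Me3SiCl, −78 °C → rt
Reagents that add atoms: chlorotrimethylsilane, C[Si](C)(C)Cl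
Why: Directed ortho-metalation should take place at the C–H flanked by two chelating MOM ethers, which outrank the methoxy group as directors, and silyl quench places the future aryne trigger there while blocking that site.

Step 3
Reactants: 4 [4-methoxy-2,6-bis(methoxymethoxy)phenyl]trimethylsilane; 5 prenyl bromide (1-bromo-3-methylbut-2-ene)
Product: 7 [4-methoxy-2,6-bis(methoxymethoxy)-3-(3-methylbut-2-en-1-yl)phenyl]trimethylsilane, via aryllithium 6 (not isolated)
Conditions: s-BuLi, TMEDA, THF, −78 °C; then CuBr·SMe2 (10 mol %), 5, −78 → 0 °C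
Reagents that add atoms: none
Why: Directed ortho-metalation at one of the two equivalent positions between a MOM ether and the methoxy group, followed by copper-catalysed allylic substitution at the unhindered CH2 terminus of prenyl bromide, should give the linear prenyl arene.

Step 4
Reactants: 7 [4-methoxy-2,6-bis(methoxymethoxy)-3-(3-methylbut-2-en-1-yl)phenyl]trimethylsilane; 5 prenyl bromide
Product: 9 [4-methoxy-2,6-bis(methoxymethoxy)-3,5-bis(3-methylbut-2-en-1-yl)phenyl]trimethylsilane, via aryllithium 8 (not isolated)
Conditions: s-BuLi, TMEDA, THF, −78 °C; then CuBr·SMe2 (10 mol %), 5, −78 → 0 °C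
Reagents that add atoms: none
Why: The last ring C–H lies between a MOM ether and the methoxy group, so chelation-assisted directed ortho-metalation at −78 °C should outrun deprotonation of the prenyl CH2, and the same copper-catalysed allylation completes the substitution pattern.

Step 5
Reactants: 9 [4-methoxy-2,6-bis(methoxymethoxy)-3,5-bis(3-methylbut-2-en-1-yl)phenyl]trimethylsilane
Product: 11 3-methoxy-5-(methoxymethoxy)-2,4-bis(3-methylbut-2-en-1-yl)-6-(trimethylsilyl)phenol, via aryl trimethylsilyl ether 10 (not isolated)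
Conditions: Me3SiOTf (1.0 equiv), 2,2′-bipyridyl (1.5 equiv), MeCN, 0 °C; then H2O, rt
Reagents that add atoms: none
Why: Silyl triflate/2,2′-bipyridyl cleavage of an aromatic MOM ether (acetal exchange to the aryl silyl ether, then hydrolysis) is non-protic, so the aryl–silicon bond flanked by two oxygens and the prenyl groups should survive; one equivalent of silyl triflate limits the reaction to mono-cleavage, with unreacted 9 recycled.

Step 6
Reactants: 11 3-methoxy-5-(methoxymethoxy)-2,4-bis(3-methylbut-2-en-1-yl)-6-(trimethylsilyl)phenol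
Product: 12 3-methoxy-5-(methoxymethoxy)-2,4-bis(3-methylbut-2-en-1-yl)-6-(trimethylsilyl)phenyl trifluoromethanesulfonate
Conditions: Tf2O, pyridine, CH2Cl2, −20 → 0 °C
Reagents that add atoms: trifluoromethanesulfonic anhydride, O=S(=O)(OS(=O)(=O)C(F)(F)F)C(F)(F)F
Why: O-Sulfonylation of an ortho-silyl phenol with triflic anhydride and pyridine is the standard entry to o-silylaryl triflates and should leave the MOM ether, the alkenes and the C–Si bond untouched.

Step 7
Reactants: 13 methyl 3-hydroxybenzoate
Product: 14 methyl 3-(methoxymethoxy)benzoate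
Conditions: MOMCl, i-Pr2NEt, CH2Cl2, 0 °C → rt
Reagents that add atoms: chloromethyl methyl ether, COCCl
Why: Williamson-type O-alkylation masks the ring B phenol, which would otherwise add to the aryne, with the same group that protects O6 of ring A.

Step 8
Reactants: 14 methyl 3-(methoxymethoxy)benzoate
Product: 15 3-(methoxymethoxy)benzoic acid
Conditions: LiOH, THF/H2O, rt; then 1 M HCl to pH 4, 0 °C
Reagents that add atoms: lithium hydroxide, [Li+].[OH-]
Why: Ester saponification by acyl–oxygen cleavage should give the acid, and the brief cold acidification to pH 4 is too mild to cleave the aryl MOM ether.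

Step 9
Reactants: 12 3-methoxy-5-(methoxymethoxy)-2,4-bis(3-methylbut-2-en-1-yl)-6-(trimethylsilyl)phenyl trifluoromethanesulfonate; 15 3-(methoxymethoxy)benzoic acid
Product: 19 [2-hydroxy-4-methoxy-6-(methoxymethoxy)-3,5-bis(3-methylbut-2-en-1-yl)phenyl][3-(methoxymethoxy)phenyl]methanone, via caesium carboxylate 16 (not isolated), via aryne 17 (not isolated), via aryl caesium adduct 18 (not isolated)
Conditions: 15 (2 equiv), Cs2CO3 (1 equiv), MeOH, rt, evaporate, dry; then 12 (1 equiv), CsF (3 equiv), THF, 125 °C, sealed tube; aq. NH4Cl work-up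
Reagents that add atoms: none
Why: Fluoride attacks silicon in 12 and the ortho triflate leaves, giving the C1–C2 aryne 17; the carboxylate oxygen of 16 adds at C2, and the aryl anion at C1 (18) attacks its own ester carbonyl through a transient four-membered alkoxide that opens to the phenoxide ketone, so the C2–O and C1–C(=O) bonds form in one operation. The closest known reaction type is the insertion of arynes into the acyl–oxygen bond of carboxylic acids, which gives o-hydroxyaryl ketones. No ring is closed and no stereocentre is created. The regioselectivity needed (oxygen at C2, acyl at C1) should follow from the inductively withdrawing MOM ether at C6, which distorts the aryne so that the distal carbon C2 is the electrophilic end and the negative charge develops at C1 next to oxygen. The chemoselectivity needed is acyl capture ahead of protonation of the aryl anion, which the dry, pre-formed caesium carboxylate in hot aprotic THF should secure, since no free acid or HF is present; this also protects the electron-rich aryl–silicon bond of 12 from protodesilylation. The base-only medium leaves the prenyl groups and both MOM ethers intact.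

Step 10
Reactants: 19 [2-hydroxy-4-methoxy-6-(methoxymethoxy)-3,5-bis(3-methylbut-2-en-1-yl)phenyl][3-(methoxymethoxy)phenyl]methanone
Product: 20 [2,6-dihydroxy-4-methoxy-3,5-bis(3-methylbut-2-en-1-yl)phenyl](3-hydroxyphenyl)methanone (CNP0425861.0)
Conditions: 3 M HCl, MeOH, 40 °C
Reagents that add atoms: none
Why: Acid-catalysed acetal exchange with methanol should remove both MOM ethers, and the mild temperature should keep the o-prenylphenols from cyclising to chromans.

**Compound list**

1 | 5-methoxyresorcinol (5-methoxybenzene-1,3-diol) | COc1cc(O)cc(O)c1 | starting material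
2 | 1-methoxy-3,5-bis(methoxymethoxy)benzene | COCOc1cc(OC)cc(OCOC)c1 | intermediate
3 | [4-methoxy-2,6-bis(methoxymethoxy)phenyl]lithium (formed in the flask) | [Li]c1c(OCOC)cc(OC)cc1OCOC | intermediate
4 | [4-methoxy-2,6-bis(methoxymethoxy)phenyl]trimethylsilane | COCOc1cc(OC)cc(OCOC)c1[Si](C)(C)C | intermediate
5 | prenyl bromide (1-bromo-3-methylbut-2-ene) | CC(C)=CCBr | starting material
6 | [6-methoxy-2,4-bis(methoxymethoxy)-3-(trimethylsilyl)phenyl]lithium (formed in the flask) | [Li]c1c(OC)cc(OCOC)c([Si](C)(C)C)c1OCOC | intermediate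
7 | [4-methoxy-2,6-bis(methoxymethoxy)-3-(3-methylbut-2-en-1-yl)phenyl]trimethylsilane | COCOc1cc(OC)c(CC=C(C)C)c(OCOC)c1[Si](C)(C)C | intermediate
8 | [6-methoxy-2,4-bis(methoxymethoxy)-5-(3-methylbut-2-en-1-yl)-3-(trimethylsilyl)phenyl]lithium (formed in the flask) | [Li]c1c(OC)c(CC=C(C)C)c(OCOC)c([Si](C)(C)C)c1OCOC | intermediate
9 | [4-methoxy-2,6-bis(methoxymethoxy)-3,5-bis(3-methylbut-2-en-1-yl)phenyl]trimethylsilane | COCOc1c(CC=C(C)C)c(OC)c(CC=C(C)C)c(OCOC)c1[Si](C)(C)C | intermediate
10 | trimethylsilyl ether of phenol 11 (formed in the flask) | COCOc1c(CC=C(C)C)c(OC)c(CC=C(C)C)c(O[Si](C)(C)C)c1[Si](C)(C)C | intermediate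
11 | 3-methoxy-5-(methoxymethoxy)-2,4-bis(3-methylbut-2-en-1-yl)-6-(trimethylsilyl)phenol | COCOc1c(CC=C(C)C)c(OC)c(CC=C(C)C)c(O)c1[Si](C)(C)C | intermediate
12 | 3-methoxy-5-(methoxymethoxy)-2,4-bis(3-methylbut-2-en-1-yl)-6-(trimethylsilyl)phenyl trifluoromethanesulfonate | COCOc1c(CC=C(C)C)c(OC)c(CC=C(C)C)c(OS(=O)(=O)C(F)(F)F)c1[Si](C)(C)C | intermediate
13 | methyl 3-hydroxybenzoate | COC(=O)c1cccc(O)c1 | starting material
14 | methyl 3-(methoxymethoxy)benzoate | COCOc1cccc(C(=O)OC)c1 | intermediate
15 | 3-(methoxymethoxy)benzoic acid | O=C(O)c1cccc(OCOC)c1 | intermediate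
16 | caesium 3-(methoxymethoxy)benzoate (formed in the flask) | COCOc1cccc(C(=O)[O-])c1.[Cs+] | intermediate
17 | 3-methoxy-5-(methoxymethoxy)-2,4-bis(3-methylbut-2-en-1-yl)benzyne, the C1–C2 aryne of ring A (formed in the flask) | COCOC1=C(CC=C(C)C)C(OC)=C(CC=C(C)C)C#C1 | intermediate
18 | {3-methoxy-5-(methoxymethoxy)-2,4-bis(3-methylbut-2-en-1-yl)-6-caesiophenyl} 3-(methoxymethoxy)benzoate (formed in the flask) | COCOc1cccc(C(=O)Oc2c(CC=C(C)C)c(OC)c(CC=C(C)C)c(OCOC)c2[Cs])c1 | intermediate
19 | [2-hydroxy-4-methoxy-6-(methoxymethoxy)-3,5-bis(3-methylbut-2-en-1-yl)phenyl][3-(methoxymethoxy)phenyl]methanone | COCOc1c(CC=C(C)C)c(OC)c(CC=C(C)C)c(O)c1C(=O)c1cccc(OCOC)c1 | intermediate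
20 | [2,6-dihydroxy-4-methoxy-3,5-bis(3-methylbut-2-en-1-yl)phenyl](3-hydroxyphenyl)methanone | COc1c(CC=C(C)C)c(O)c(C(=O)c2cccc(O)c2)c(O)c1CC=C(C)C | target

**Step count and risks**

Total step count: 10. Longest linear sequence: 8 steps (steps 1–6, 9 and 10); steps 7 and 8 make the acid partner.

Most likely to fail, first: step 9. On the hindered, tetrasubstituted aryne the aryl anion may be quenched before it reaches the ester carbonyl, so that the reaction stops at O-arylation, or the carboxylate may add at the wrong aryne carbon because the C3 prenyl group shields C2. The fallback sets out from 9 and 14 and rejoins the route at the target 20 without an aryne. Fluoride (Bu4NF, DMF, 80 °C) removes the silyl group of 9 to give 2-methoxy-4,6-bis(methoxymethoxy)-1,3-bis(3-methylbut-2-en-1-yl)benzene F1. s-BuLi/TMEDA at −78 °C metalates the position between the two MOM ethers to give [4-methoxy-2,6-bis(methoxymethoxy)-3,5-bis(3-methylbut-2-en-1-yl)phenyl]lithium F2. This is acylated in a Weinreb ketone synthesis with N-methoxy-3-(methoxymethoxy)-N-methylbenzamide F3, made from ester 14 with MeNHOMe·HCl and i-PrMgCl, to give [4-methoxy-2,6-bis(methoxymethoxy)-3,5-bis(3-methylbut-2-en-1-yl)phenyl][3-(methoxymethoxy)phenyl]methanone F4. The conditions of step 10 then remove all three MOM groups to give 20.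

Second: step 5. The two MOM ethers of 9 are equivalent and crowded, so cleavage may be sluggish or unselective, with mono-cleavage accompanied by unreacted material and double cleavage. The fallback sets out from 9 and returns at 11. Excess Me3SiOTf/2,2′-bipyridyl followed by water cleaves both acetals to 5-methoxy-4,6-bis(3-methylbut-2-en-1-yl)-2-(trimethylsilyl)benzene-1,3-diol F5. NaH (2.2 equiv) in THF/DMF converts it into the disodium salt of this resorcinol F6. MOMCl (1.0 equiv) at −40 °C should alkylate it once, because the dianion is far more nucleophilic than the monoanion of the product, giving 11.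

Third: step 4. Deprotonation at the benzylic-allylic CH2 of the prenyl group already present may compete with ring metalation and lead to isomerised or branched side chains. The fallback sets out from 2 and returns at 9; it generates every aryllithium by bromine–lithium exchange instead of deprotonation.
- NBS (3.1 equiv) in MeCN brominates all three ring positions of 2 to give 1,3,5-tribromo-2-methoxy-4,6-bis(methoxymethoxy)benzene F7.
- n-BuLi (1 equiv) at −78 °C should exchange the bromine held between the two chelating MOM ethers, giving [3,5-dibromo-4-methoxy-2,6-bis(methoxymethoxy)phenyl]lithium F8; Me3SiCl converts it into [3,5-dibromo-4-methoxy-2,6-bis(methoxymethoxy)phenyl]trimethylsilane F9.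
- A second exchange gives [3-bromo-6-methoxy-2,4-bis(methoxymethoxy)-5-(trimethylsilyl)phenyl]lithium F10; CuBr·SMe2-catalysed coupling with 5 gives [3-bromo-4-methoxy-2,6-bis(methoxymethoxy)-5-(3-methylbut-2-en-1-yl)phenyl]trimethylsilane F11.
- A last exchange at −78 °C, faster than any deprotonation of the side chain, gives aryllithium 8, and coupling with 5 as in step 4 gives 9.

**Further compounds**

F1 | step 9 | 2-methoxy-4,6-bis(methoxymethoxy)-1,3-bis(3-methylbut-2-en-1-yl)benzene | COCOc1cc(OCOC)c(CC=C(C)C)c(OC)c1CC=C(C)C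
F2 | step 9 | [4-methoxy-2,6-bis(methoxymethoxy)-3,5-bis(3-methylbut-2-en-1-yl)phenyl]lithium | [Li]c1c(OCOC)c(CC=C(C)C)c(OC)c(CC=C(C)C)c1OCOC
F3 | step 9 | N-methoxy-3-(methoxymethoxy)-N-methylbenzamide | COCOc1cccc(C(=O)N(C)OC)c1
F4 | step 9 | [4-methoxy-2,6-bis(methoxymethoxy)-3,5-bis(3-methylbut-2-en-1-yl)phenyl][3-(methoxymethoxy)phenyl]methanone | COCOc1cccc(C(=O)c2c(OCOC)c(CC=C(C)C)c(OC)c(CC=C(C)C)c2OCOC)c1
F5 | step 5 | 5-methoxy-4,6-bis(3-methylbut-2-en-1-yl)-2-(trimethylsilyl)benzene-1,3-diol | COc1c(CC=C(C)C)c(O)c([Si](C)(C)C)c(O)c1CC=C(C)C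
F6 | step 5 | disodium 5-methoxy-4,6-bis(3-methylbut-2-en-1-yl)-2-(trimethylsilyl)benzene-1,3-diolate | COc1c(CC=C(C)C)c([O-])c([Si](C)(C)C)c([O-])c1CC=C(C)C.[Na+].[Na+]
F7 | step 4 | 1,3,5-tribromo-2-methoxy-4,6-bis(methoxymethoxy)benzene | COCOc1c(Br)c(OC)c(Br)c(OCOC)c1Br
F8 | step 4 | [3,5-dibromo-4-methoxy-2,6-bis(methoxymethoxy)phenyl]lithium | [Li]c1c(OCOC)c(Br)c(OC)c(Br)c1OCOC
F9 | step 4 | [3,5-dibromo-4-methoxy-2,6-bis(methoxymethoxy)phenyl]trimethylsilane | COCOc1c(Br)c(OC)c(Br)c(OCOC)c1[Si](C)(C)C
F10 | step 4 | [3-bromo-6-methoxy-2,4-bis(methoxymethoxy)-5-(trimethylsilyl)phenyl]lithium | [Li]c1c(OC)c(Br)c(OCOC)c([Si](C)(C)C)c1OCOC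
F11 | step 4 | [3-bromo-4-methoxy-2,6-bis(methoxymethoxy)-5-(3-methylbut-2-en-1-yl)phenyl]trimethylsilane | COCOc1c(Br)c(OC)c(CC=C(C)C)c(OCOC)c1[Si](C)(C)C
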